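The furochromane ketal is cut into lasiodiplodin and a chiral dihydrofuran. Everything rests on assembling that five-membered ring across its O–CH2 bond and its CH(CH3)–CH(ring-fusion) bond. The key step exploits the fact that the ring oxygen, the ketal carbon and the ring-fusion carbon of the tetrahydrofuran ring are the enol O–C=C of a β-keto ester, a C,O-bis-nucleophile, whereas the OCH2–CH(CH3) edge is a 1,2-bis-electrophile. Methyl acetoacetate and (Z)-1-bromo-1-nitropropene undergo a thiourea-catalysed Michael/O-alkylation domino that forms both bonds and sets the methyl-bearing stereocentre, the only one of the ketal domain that cannot equilibrate. Denitration, reduction and an acid-mediated arylation/ketalisation with lasiodiplodin finish the target.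

Key step: step 7

Remark: the target is read as R at the lactone carbon and S,S,S at the methyl-bearing carbon, the ring-fusion carbon and the ketal carbon; the nitro group on the OCH carbon is a temporary activating group that step 8 removes.

Step 1
Reactants: 1 2,4-dimethoxy-6-methylbenzoic acid; 2 5-bromopent-1-ene
Product: 3 2-(hex-5-en-1-yl)-4,6-dimethoxybenzoic acid
Conditions: LiN(i-Pr)2 (2.2 equiv), THF, −78 °C; then 2, −78 → 0 °C; aq. HCl work-up
Reagents that add atoms: none
Why: Creger-type lateral lithiation gives the carboxylate-directed benzylic dianion of the o-toluic acid, which is alkylated at the benzylic carbon by the primary bromide (SN2), so the alkenyl arm is installed without an ester hydrolysis step.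

Step 2
Reactants: 3 2-(hex-5-en-1-yl)-4,6-dimethoxybenzoic acid; 4 (S)-pent-4-en-2-ol
Product: 5 (R)-pent-4-en-2-yl 2-(hex-5-en-1-yl)-4,6-dimethoxybenzoate
Conditions: PPh3, DIAD, THF, 0 °C → rt
Reagents that add atoms: none
Why: Mitsunobu esterification, in which the hindered 2,6-disubstituted benzoate is the nucleophile and displaces the activated secondary alcohol with inversion, so (S)-4 should give the (R)-ester that carries the lactone stereocentre.

Step 3
Reactants: 5 (R)-pent-4-en-2-yl 2-(hex-5-en-1-yl)-4,6-dimethoxybenzoate
Product: 7 (R)-O-methyllasiodiplodin, via macrocyclic alkene 6 (not isolated)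
Conditions: second-generation Grubbs catalyst (5 mol%), CH2Cl2 (2 mM), 40 °C; then solvent exchange to EtOAc, Pd/C, H2 (1 atm), rt
Reagents that add atoms: none
Why: Ring-closing metathesis of the two terminal alkenes closes the 12-membered lactone under high dilution, and the E/Z mixture is hydrogenated in the same flask, so alkene geometry is irrelevant and the stereocentre is untouched.

Step 4
Reactants: 7 (R)-O-methyllasiodiplodin
Product: 8 (R)-lasiodiplodin
Conditions: NaSEt (4 equiv), DMF, 110 °C; aq. HCl work-up
Reagents that add atoms: none
Why: Nucleophilic (SN2) O-demethylation by thiolate should occur at the unhindered methoxy group para to the lactone carbonyl rather than at the ortho methoxy group wedged beside the ester, which frees the phenol needed in step 10.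

Step 5
Reactants: 9 bromonitromethane; 10 acetaldehyde
Product: 11 1-bromo-1-nitropropan-2-ol (diastereomer mixture)
Conditions: NaI (15 mol%), THF, rt
Reagents that add atoms: none
Why: Henry (nitroaldol) addition of the acidic bromonitromethane to acetaldehyde under mild iodide catalysis; both new stereocentres are erased in step 6.

Step 6
Reactants: 11 1-bromo-1-nitropropan-2-ol
Product: 12 (Z)-1-bromo-1-nitroprop-1-ene
Conditions: MsCl (1.2 equiv), i-Pr2NEt (2.4 equiv), CH2Cl2, −20 → 0 °C; used as a cold stock solution
Reagents that add atoms: none
Why: Mesylation and E1cB elimination of the β-hydroxy nitro compound give the conjugated nitroalkene, the Z isomer (nitro trans to methyl) being the thermodynamic one.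

Step 7
Reactants: 13 methyl acetoacetate; 12 (Z)-1-bromo-1-nitroprop-1-ene
Product: 15 methyl (4S,5S)-2,4-dimethyl-5-nitro-4,5-dihydrofuran-3-carboxylate, via Michael adduct 14 (not isolated)
Conditions: 1-[3,5-bis(trifluoromethyl)phenyl]-3-[(1R,2R)-2-(dimethylamino)cyclohexyl]thiourea (10 mol%), toluene, −30 °C; then i-Pr2NEt (1.1 equiv), −30 → 0 °C
Reagents that add atoms: none
Why: The thiourea binds the nitro group of 12 while its tertiary amine delivers the enol of 13, so conjugate addition at the methyl-bearing β-carbon forms the C–C bond; after the bromonitronate is protonated to 14 and the amine base is added, the ketone enol oxygen displaces bromide at the CH(Br)NO2 carbon and forms the O–CH bond. The closest known reaction type is the bifunctional-thiourea-catalysed Michael addition/O-alkylation domino (an interrupted Feist–Benary-type annulation) of 1,3-dicarbonyl compounds with (Z)-α-bromonitroalkenes, which gives trans-5-nitro-4,5-dihydrofurans. The ring closes in the 5-exo-tet mode. The methyl-bearing stereocentre (4S) is set by the catalyst through Re-face attack on the β-carbon of 12 (the R,R antipode is chosen by analogy with its facial bias towards (E)-nitroalkenes, and the S,S antipode is equally available should the sense prove opposite); the nitro-bearing carbon ends trans (5S) by equilibration through the nitronate and does not matter, because it becomes CH2 in step 8. The step needs O- rather than C-alkylation (nitrocyclopropane) and no loss of HNO2: the enolisable ketone of the β-keto ester should close the five-membered ring in preference to a fully substituted cyclopropane, and low temperature with one equivalent of hindered amine should keep 15 from aromatising.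

Step 8
Reactants: 15 methyl (4S,5S)-2,4-dimethyl-5-nitro-4,5-dihydrofuran-3-carboxylate
Product: 16 methyl (S)-2,4-dimethyl-4,5-dihydrofuran-3-carboxylate
Conditions: Bu3SnH (1.3 equiv), AIBN (0.2 equiv), toluene, 80 °C
Reagents that add atoms: none
Why: Ono-type radical denitration, in which the stannyl radical adds to the nitro group and the resulting α-alkoxy radical is reduced by Bu3SnH; the C4 stereocentre is not involved, and neutral, base-free conditions should avoid HNO2 elimination to the furan.

Step 9
Reactants: 16 methyl (S)-2,4-dimethyl-4,5-dihydrofuran-3-carboxylate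
Product: 17 (S)-(2,4-dimethyl-4,5-dihydrofuran-3-yl)methanol
Conditions: LiAlH4, Et2O, −10 → 0 °C; Na2SO4·10H2O quench; used at once
Reagents that add atoms: none
Why: Hydride reduction of the vinylogous carbonate ester to the allylic alcohol at low temperature leaves the enol ether and the stereocentre untouched.

Step 10
Reactants: 8 (R)-lasiodiplodin; 17 (S)-(2,4-dimethyl-4,5-dihydrofuran-3-yl)methanol
Product: 19 lasiodiplactone A, via benzylated dihydrofuran 18 (not isolated)
Conditions: BF3·OEt2 (1.0 equiv), MgSO4, Et2O/CH2Cl2, −78 → 0 °C
Reagents that add atoms: none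
Why: Friedel–Crafts-type electrophilic aromatic substitution followed by ketalisation: BF3 ionises 17 to a 3-methylene-oxolan-2-ylium ion that should alkylate 8 at the carbon ortho to the phenol and para to the methoxy group, and the phenol then adds reversibly to the enol ether of 18, so the cis-fused ketal with the benzylic CH2 trans to the methyl group (ring-fusion and ketal carbons S,S, dictated by the S methyl centre) forms under thermodynamic control.

Compound list
1 | 2,4-dimethoxy-6-methylbenzoic acid | COc1cc(C)c(C(=O)O)c(OC)c1 | starting material
2 | 5-bromopent-1-ene | C=CCCCBr | starting material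
3 | 2-(hex-5-en-1-yl)-4,6-dimethoxybenzoic acid | C=CCCCCc1cc(OC)cc(OC)c1C(=O)O | intermediate
4 | (S)-pent-4-en-2-ol | C[C@H](O)CC=C | starting material
5 | (R)-pent-4-en-2-yl 2-(hex-5-en-1-yl)-4,6-dimethoxybenzoate | C=CCCCCc1cc(OC)cc(OC)c1C(=O)O[C@H](C)CC=C | intermediate
6 | macrocyclic alkene, the 12-membered metathesis lactone with a CH=CH two carbons from the lactone CH (E/Z mixture, formed in the flask in step 3) | COc1cc(OC)cc2c1C(=O)O[C@H](C)CC=CCCCC2 | intermediate
7 | (R)-O-methyllasiodiplodin | COc1cc(OC)cc2c1C(=O)O[C@H](C)CCCCCCC2 | intermediate
8 | (R)-lasiodiplodin | COc1cc(O)cc2c1C(=O)O[C@H](C)CCCCCCC2 | intermediate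
9 | bromonitromethane | [O-][N+](=O)CBr | starting material
10 | acetaldehyde | CC=O | starting material
11 | 1-bromo-1-nitropropan-2-ol (diastereomer mixture) | CC(O)C(Br)[N+](=O)[O-] | intermediate
12 | (Z)-1-bromo-1-nitroprop-1-ene | C/C=C(\Br)[N+](=O)[O-] | intermediate
13 | methyl acetoacetate | COC(=O)CC(C)=O | starting material
14 | methyl (3S)-2-acetyl-4-bromo-3-methyl-4-nitrobutanoate (Michael adduct, mixture at C2 and C4, formed in the flask in step 7) | COC(=O)C(C(C)=O)[C@H](C)C(Br)[N+](=O)[O-] | intermediate
15 | methyl (4S,5S)-2,4-dimethyl-5-nitro-4,5-dihydrofuran-3-carboxylate | CC1=C(C(=O)OC)[C@H](C)[C@@H]([N+](=O)[O-])O1 | intermediate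
16 | methyl (S)-2,4-dimethyl-4,5-dihydrofuran-3-carboxylate | CC1=C(C(=O)OC)[C@H](C)CO1 | intermediate
17 | (S)-(2,4-dimethyl-4,5-dihydrofuran-3-yl)methanol | CC1=C(CO)[C@H](C)CO1 | intermediate
18 | lasiodiplodin carrying the [(S)-2,4-dimethyl-4,5-dihydrofuran-3-yl]methyl group on the arene carbon between the phenol and the alkyl chain (formed in the flask in step 10) | COc1cc(O)c(CC2=C(C)OC[C@H]2C)c2c1C(=O)O[C@H](C)CCCCCCC2 | intermediate
19 | lasiodiplactone A | COc1cc2c(c3c1C(=O)O[C@H](C)CCCCCCC3)C[C@H]1[C@H](C)CO[C@@]1(C)O2 | target

Total step count: 10. Longest linear sequence: 6 steps (steps 5, 6, 7, 8, 9 and 10).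

Steps most likely to fail

Step 7. The small, volatile aliphatic bromonitroalkene may be discriminated poorly by the catalyst, closure may go through carbon to a nitrocyclopropane, or base may induce loss of HNO2 and aromatisation. The fallback sets out from 13 and comes back at 15, still forming both bonds in one flask. Commercial 1-nitropropan-2-ol F1 is dehydrated (MsCl, Et3N) to (E)-1-nitroprop-1-ene F2, an acceptor class with broad precedent in thiourea- or squaramide-catalysed additions of 1,3-dicarbonyl compounds. Addition of 13 gives methyl (3S)-2-acetyl-3-methyl-4-nitrobutanoate F3. Without isolation, I2 and K2CO3 iodinate the nitronate to methyl (3S)-2-acetyl-4-iodo-3-methyl-4-nitrobutanoate F4, whose enol oxygen displaces iodide to give 15. The ring closure thus becomes oxidative and the acceptor carries no halogen during the enantio-determining step.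

Step 10. Alkylation may occur at the other free arene carbon (between the two oxygens) or on oxygen, and the acid-labile alcohol 17 may self-condense or aromatise before it is captured. The fallback sets out from 7 and 16 and comes back at 19, fixing the aryl–carbon bond before the ketal is made. Rieche formylation of 7 (Cl2CHOMe, TiCl4) at the position para to the ortho-methoxy group gives the formyl derivative of O-methyllasiodiplodin F5. BCl3 at −78 °C removes only the methyl ether chelated to the new aldehyde and gives the formyl lasiodiplodin F6, and NaBH4 gives the hydroxymethyl lasiodiplodin F7. In parallel, 16 is saponified (LiOH) to (S)-2,4-dimethyl-4,5-dihydrofuran-3-carboxylic acid F8, which loses CO2 on gentle warming to (S)-3,5-dimethyl-2,3-dihydrofuran F9. Heating F7 with F9 (toluene, 120 °C) generates the o-quinone methide by loss of water, and an inverse-demand hetero-Diels–Alder reaction on the face anti to the methyl group gives 19. A trace of pyridinium tosylate would equilibrate the ketal to the same thermodynamic isomer.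

Step 8. Thermal or adventitious-base elimination of HNO2 may aromatise the ring and erase the stereocentre, or the tin hydride chain may stall. The fallback sets out from 15 and comes back at 19, moving the denitration to a stage where elimination can no longer give a furan. i-Bu2AlH (CH2Cl2, −78 °C) reduces the ester to (4S,5S)-(2,4-dimethyl-5-nitro-4,5-dihydrofuran-3-yl)methanol F10. The BF3·OEt2 union with 8 as in step 10 gives the nitro ketal F11 (19 with a nitro group on the OCH carbon, trans to the methyl group). Bu3SnH/AIBN then removes the nitro group as the last operation.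

Further compounds
F1 | step 7 | 1-nitropropan-2-ol | CC(O)C[N+](=O)[O-]
F2 | step 7 | (E)-1-nitroprop-1-ene | C/C=C/[N+](=O)[O-]
F3 | step 7 | methyl (3S)-2-acetyl-3-methyl-4-nitrobutanoate | COC(=O)C(C(C)=O)[C@H](C)C[N+](=O)[O-]
F4 | step 7 | methyl (3S)-2-acetyl-4-iodo-3-methyl-4-nitrobutanoate | COC(=O)C(C(C)=O)[C@H](C)C(I)[N+](=O)[O-]
F5 | step 10 | formyl derivative of (R)-O-methyllasiodiplodin (CHO between the para-methoxy group and the alkyl chain) | COc1cc(OC)c(C=O)c2c1C(=O)O[C@H](C)CCCCCCC2
F6 | step 10 | formyl derivative of (R)-lasiodiplodin (CHO ortho to the phenol) | COc1cc(O)c(C=O)c2c1C(=O)O[C@H](C)CCCCCCC2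
F7 | step 10 | hydroxymethyl derivative of (R)-lasiodiplodin (CH2OH ortho to the phenol) | COc1cc(O)c(CO)c2c1C(=O)O[C@H](C)CCCCCCC2
F8 | step 10 | (S)-2,4-dimethyl-4,5-dihydrofuran-3-carboxylic acid | CC1=C(C(=O)O)[C@H](C)CO1
F9 | step 10 | (S)-3,5-dimethyl-2,3-dihydrofuran | CC1=C[C@H](C)CO1
F10 | step 8 | (4S,5S)-(2,4-dimethyl-5-nitro-4,5-dihydrofuran-3-yl)methanol | CC1=C(CO)[C@H](C)[C@@H]([N+](=O)[O-])O1
F11 | step 8 | nitro ketal, lasiodiplactone A with a nitro group on the OCH carbon trans to the methyl group | COc1cc2c(c3c1C(=O)O[C@H](C)CCCCCCC3)C[C@H]1[C@H](C)[C@@H]([N+](=O)[O-])O[C@@]1(C)O2
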